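**Plan**

- Retrosynthetic cuts, in order: the fourteen benzyl ethers and two C8 bromine caps; the interflavan bond C4(upper)–C6(lower); the gallate ester C–O bond of the lower unit; in the upper unit the aryl ether bond O1–C8a of ring C; then C4–C4a (ring A to the chain) and C2–C3 (aldol).
- Forward: the chain C2–C3–C4 of the upper unit comes from a glycolate aldol reaction on the ring B aldehyde. Ring A is added at C4 as a 2-fluoro-4,6-bis(benzyloxy)phenyl ketone, which is reduced. Ring C is then closed by O1–C8a, C8 is brominated, and C4 is joined to C6 of the lower unit, made from natural (−)-epigallocatechin by phenol benzylation, galloylation at O3 and C8 bromination. Hydrogenolysis ends the route.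
- Feature used: in ring A the ether carbon C8a is meta to the oxygen-bearing carbons C5 and C7 and is tied to the C2 oxygen by the chain C2–C3–C4–C4a. A C2 alkoxide can therefore displace fluoride from C8a through a six-membered transition state, and the C5 and C7 oxygens do not donate into the attacked carbon.
- Stereochemistry: upper C2 and C3 come from the Evans syn-aldol reaction and stay 2,3-cis because the ring closure breaks no bond at a stereocenter. Upper C4 comes from anti attack on the cyclic C4 cation (3,4-trans). Lower C2 and C3 come with (−)-epigallocatechin.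
- The 4→6 connectivity follows from the bromine at C8 of the lower unit, which leaves C6 as its only free ring A carbon; the bromine at C8 of the upper unit holds back self-condensation.

Key step: step 8

Remark: the configuration of the C4 carbinol carried from the ketone reduction to the coupling is not decisive, because C4 becomes planar in the coupling; the epimer expected from the reduction is drawn. (S)-4-Benzyloxazolidin-2-one, (benzyloxy)acetyl chloride, 3,4,5-tris(benzyloxy)benzaldehyde, 4-bromo-3,5-difluorophenol, (−)-epigallocatechin and 3,4,5-tris(benzyloxy)benzoic acid are taken as commercial.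

**Route**

Step 1
Reactants: 1 (S)-4-benzyloxazolidin-2-one; 2 (benzyloxy)acetyl chloride
Product: 3 (S)-4-benzyl-3-[(benzyloxy)acetyl]oxazolidin-2-one
Conditions: Et3N, DMAP (cat.), CH2Cl2, 0 °C → rt
Reagents that add atoms: none
Why: DMAP-catalysed N-acylation of the oxazolidinone (nucleophilic acyl substitution) installs the glycolate unit that becomes C3, with its benzyl-protected oxygen, and C4 of the upper unit.

Step 2
Reactants: 3 (S)-4-benzyl-3-[(benzyloxy)acetyl]oxazolidin-2-one; 4 3,4,5-tris(benzyloxy)benzaldehyde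
Product: 6 (S)-4-benzyl-3-[(2S,3R)-2-(benzyloxy)-3-hydroxy-3-[3,4,5-tris(benzyloxy)phenyl]propanoyl]oxazolidin-2-one, via dibutylboron Z-enolate 5 (not isolated)
Conditions: Bu2BOTf, Et3N, CH2Cl2, −78 → 0 °C; then 4, −78 → 0 °C; pH 7 buffer, MeOH, H2O2
Reagents that add atoms: none
Why: Evans syn-aldol reaction, in which the Z-enolate 5 reacts through a closed Zimmerman–Traxler chair and the benzyl group of the auxiliary shields one enolate face, so the 2,3-syn adduct with (2S,3R) configuration (the future C3 and C2 of the upper unit) should form.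

Step 3
Reactants: 6 (S)-4-benzyl-3-[(2S,3R)-2-(benzyloxy)-3-hydroxy-3-[3,4,5-tris(benzyloxy)phenyl]propanoyl]oxazolidin-2-one
Product: 7 (2S,3R)-2-(benzyloxy)-3-hydroxy-N-methoxy-N-methyl-3-[3,4,5-tris(benzyloxy)phenyl]propanamide
Conditions: AlMe3, MeONHMe·HCl, CH2Cl2, −10 °C → rt; 1 M HCl work-up
Reagents that add atoms: N,O-dimethylhydroxylamine hydrochloride, CNOC.Cl
Why: Aluminium-amide transamination of the imide, helped by the free β-hydroxyl, releases the auxiliary and gives the Weinreb amide without touching either stereocenter.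

Step 4
Reactants: 8 4-bromo-3,5-difluorophenol
Product: 9 5-(benzyloxy)-2-bromo-1,3-difluorobenzene
Conditions: BnBr, K2CO3, DMF, rt
Reagents that add atoms: benzyl bromide, BrCc1ccccc1
Why: Williamson etherification of the phenol gives the first benzyl ether of ring A on a symmetric arene.

Step 5
Reactants: 9 5-(benzyloxy)-2-bromo-1,3-difluorobenzene
Product: 10 1,5-bis(benzyloxy)-2-bromo-3-fluorobenzene
Conditions: BnOH (1.0 equiv), NaH (1.05 equiv), NMP, 0 → 70 °C
Reagents that add atoms: benzyl alcohol, OCc1ccccc1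
Why: SNAr of one of the two equivalent fluorides (each ortho to bromine and meta to the other fluorine) by NaOBn should stop after one substitution because the new alkoxy group slows the second, and the symmetry of 9 makes the substitution pattern of 10 unambiguous.

Step 6
Reactants: 10 1,5-bis(benzyloxy)-2-bromo-3-fluorobenzene; 7 (2S,3R)-2-(benzyloxy)-3-hydroxy-N-methoxy-N-methyl-3-[3,4,5-tris(benzyloxy)phenyl]propanamide
Product: 12 (2S,3R)-1-[2,4-bis(benzyloxy)-6-fluorophenyl]-2-(benzyloxy)-3-hydroxy-3-[3,4,5-tris(benzyloxy)phenyl]propan-1-one, via aryllithium 11 (not isolated)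
Conditions: 10 (2.5 equiv), n-BuLi (2.4 equiv), THF, −78 °C; then 7, −78 → −60 °C; aq. NH4Cl
Reagents that add atoms: none
Why: Bromine–lithium exchange gives the ortho-fluoro aryllithium 11, which at low temperature adds to the Weinreb amide after one equivalent has deprotonated the hydroxyl; the chelated tetrahedral adduct prevents over-addition and the stereocenters are not touched.

Step 7
Reactants: 12 (2S,3R)-1-[2,4-bis(benzyloxy)-6-fluorophenyl]-2-(benzyloxy)-3-hydroxy-3-[3,4,5-tris(benzyloxy)phenyl]propan-1-one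
Product: 13 (1R,2S,3R)-1-[2,4-bis(benzyloxy)-6-fluorophenyl]-2-(benzyloxy)-3-[3,4,5-tris(benzyloxy)phenyl]propane-1,3-diol
Conditions: Me4NBH(OAc)3, MeCN/AcOH, −30 °C
Reagents that add atoms: none
Why: Evans–Saksena reduction, in which the hydroxyl exchanges an acetate on boron and delivers hydride intramolecularly through a chair transition state, should give the 1,3-anti diol (new center 1R), although either epimer would serve.

Step 8
Reactants: 13 (1R,2S,3R)-1-[2,4-bis(benzyloxy)-6-fluorophenyl]-2-(benzyloxy)-3-[3,4,5-tris(benzyloxy)phenyl]propane-1,3-diol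
Product: 15 (2R,3R,4R)-3,5,7-tris(benzyloxy)-2-[3,4,5-tris(benzyloxy)phenyl]chroman-4-ol, via potassium alkoxide 14 (not isolated)
Conditions: KOtBu (1.5 equiv), 18-crown-6 (0.2 equiv), THF/DMF, 0 → 50 °C
Reagents that add atoms: none
Why: KOtBu converts the diol into potassium alkoxide 14, whose C2 oxygen adds to the fluorine-bearing carbon C8a of the 2-fluoro-4,6-bis(benzyloxy)phenyl group and expels fluoride (addition–elimination, SNAr), which forms O1–C8a. The closest known reaction type is the intramolecular SNAr etherification of an alkoxide onto an aryl fluoride to give a chroman, a closure that has been used with this reversed polarity for flavan-3-ol rings. Ring C closes in the 6-exo-trig mode at C8a, the charge being taken up by C8, C6 and C4a of ring A. No stereocenter is made: C2 and C3 keep the configuration of step 2 because no bond to either is broken, so the 2,3-cis relation, which a closure through a C2 cation would not hold, is retained, and the C4 carbinol passes through as the leaving group for step 13. The step needs selection between two alkoxides and two ortho carbons: the C4 alkoxide could only close a four-membered ring, and of C5 and C8a only C8a carries fluoride, a far better leaving group than benzyl oxide. The oxygens at C5 and C7 are meta to C8a and do not donate into the attacked carbon, so the crown-ether-activated potassium alkoxide should react at moderate temperature.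

Step 9
Reactants: 15 (2R,3R,4R)-3,5,7-tris(benzyloxy)-2-[3,4,5-tris(benzyloxy)phenyl]chroman-4-ol
Product: 16 (2R,3R,4R)-3,5,7-tris(benzyloxy)-8-bromo-2-[3,4,5-tris(benzyloxy)phenyl]chroman-4-ol
Conditions: NBS (1.0 equiv), CH2Cl2, −78 → −30 °C
Reagents that add atoms: N-bromosuccinimide, O=C1CCC(=O)N1Br
Why: Electrophilic bromination of the phloroglucinol-type ring A, far more nucleophilic than ring B, should go to C8 as in other 5,7-bis(benzyloxy)flavans and caps the most nucleophilic carbon of the future electrophile.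

Step 10
Reactants: 17 (−)-epigallocatechin
Product: 18 (2R,3R)-5,7-bis(benzyloxy)-2-[3,4,5-tris(benzyloxy)phenyl]chroman-3-ol
Conditions: BnBr (5.5 equiv), K2CO3, DMF, 0 °C → rt, argon
Reagents that add atoms: benzyl bromide, BrCc1ccccc1
Why: Williamson etherification under a carbonate base alkylates the five phenols but not the secondary C3 alcohol, which is not deprotonated, and the exclusion of air and the low temperature should keep the pyrogallol ring from oxidation and C2 from epimerisation.

Step 11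
Reactants: 18 (2R,3R)-5,7-bis(benzyloxy)-2-[3,4,5-tris(benzyloxy)phenyl]chroman-3-ol; 19 3,4,5-tris(benzyloxy)benzoic acid
Product: 20 (2R,3R)-5,7-bis(benzyloxy)-2-[3,4,5-tris(benzyloxy)phenyl]chroman-3-yl 3,4,5-tris(benzyloxy)benzoate
Conditions: 19 (1.5 equiv), DCC (1.6 equiv), DMAP (0.3 equiv), CH2Cl2, 0 °C → rt
Reagents that add atoms: none
Why: Steglich esterification, in which DCC activates the acid and DMAP transfers the acyl group to the hindered axial C3 hydroxyl, forms the gallate ester with retention at C3 because the C3–O bond is not broken.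

Step 12
Reactants: 20 (2R,3R)-5,7-bis(benzyloxy)-2-[3,4,5-tris(benzyloxy)phenyl]chroman-3-yl 3,4,5-tris(benzyloxy)benzoate
Product: 21 (2R,3R)-5,7-bis(benzyloxy)-8-bromo-2-[3,4,5-tris(benzyloxy)phenyl]chroman-3-yl 3,4,5-tris(benzyloxy)benzoate
Conditions: NBS (1.0 equiv), CH2Cl2, −78 → 0 °C
Reagents that add atoms: N-bromosuccinimide, O=C1CCC(=O)N1Br
Why: Electrophilic bromination of ring A at C8, the usual site in 5,7-bis(benzyloxy)flavans, leaves C6 as the only free carbon of the phloroglucinol ring and so fixes the 4→6 connectivity.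

Step 13
Reactants: 16 (2R,3R,4R)-3,5,7-tris(benzyloxy)-8-bromo-2-[3,4,5-tris(benzyloxy)phenyl]chroman-4-ol; 21 (2R,3R)-5,7-bis(benzyloxy)-8-bromo-2-[3,4,5-tris(benzyloxy)phenyl]chroman-3-yl 3,4,5-tris(benzyloxy)benzoate
Product: 23 (2R,3R)-5,7-bis(benzyloxy)-8-bromo-6-[(2R,3R)-3,5,7-tris(benzyloxy)-8-bromo-2-[3,4,5-tris(benzyloxy)phenyl]chroman-4-yl]-2-[3,4,5-tris(benzyloxy)phenyl]chroman-3-yl 3,4,5-tris(benzyloxy)benzoate (upper C4 aryl trans to the C3 benzyloxy group), via flavan-4-yl cation 22 (not isolated)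
Conditions: 21 (3 equiv), BF3·OEt2 (0.3 equiv), 4 Å molecular sieves, CH2Cl2, −78 → −30 °C, slow addition of 16
Reagents that add atoms: none
Why: BF3·OEt2 ionises the C4 carbinol to benzylic cation 22, stabilised by O1 and the C5 and C7 oxygens, and C6 of 21 attacks it in a Friedel–Crafts alkylation of the kind used for halogen-capped flavan couplings; the nucleophile enters anti to the C3 benzyloxy and C2 aryl groups, which sets C4 with the 3,4-trans (4β) configuration, while the C8 bromine of 16 and slow addition to excess 21 hold back self-condensation.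

Step 14
Reactants: 23 the protected dibromo dimer of step 13
Product: 24 epigallocatechin-(4β→6)-epigallocatechin 3-O-gallate, upper unit (2R,3R,4S), lower unit (2R,3R)
Conditions: H2 (1 atm), Pd(OH)2/C, Et3N (2.2 equiv), THF/MeOH/H2O, rt
Reagents that add atoms: none
Why: Hydrogenolysis over Pd(OH)2/C should cleave the fourteen benzyl ethers and both aryl C–Br bonds in one operation while Et3N takes up the hydrogen bromide, and neither the gallate ester nor any stereocenter is affected.

**Compound list**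

1 | (S)-4-benzyloxazolidin-2-one | O=C1N[C@@H](Cc2ccccc2)CO1 | starting material
2 | (benzyloxy)acetyl chloride | O=C(Cl)COCc1ccccc1 | starting material
3 | (S)-4-benzyl-3-[(benzyloxy)acetyl]oxazolidin-2-one | O=C(COCc1ccccc1)N1C(=O)OC[C@@H]1Cc1ccccc1 | intermediate
4 | 3,4,5-tris(benzyloxy)benzaldehyde | O=Cc1cc(OCc2ccccc2)c(OCc2ccccc2)c(OCc2ccccc2)c1 | starting material
5 | dibutylboron Z-enolate of 3 (not isolated) | CCCCB(CCCC)O/C(=C\OCc1ccccc1)N1C(=O)OC[C@@H]1Cc1ccccc1 | intermediate
6 | (S)-4-benzyl-3-[(2S,3R)-2-(benzyloxy)-3-hydroxy-3-[3,4,5-tris(benzyloxy)phenyl]propanoyl]oxazolidin-2-one | O[C@H](c1cc(OCc2ccccc2)c(OCc2ccccc2)c(OCc2ccccc2)c1)[C@H](OCc1ccccc1)C(=O)N1C(=O)OC[C@@H]1Cc1ccccc1 | intermediate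
7 | (2S,3R)-2-(benzyloxy)-3-hydroxy-N-methoxy-N-methyl-3-[3,4,5-tris(benzyloxy)phenyl]propanamide | O[C@H](c1cc(OCc2ccccc2)c(OCc2ccccc2)c(OCc2ccccc2)c1)[C@H](OCc1ccccc1)C(=O)N(C)OC | intermediate
8 | 4-bromo-3,5-difluorophenol | Oc1cc(F)c(Br)c(F)c1 | starting material
9 | 5-(benzyloxy)-2-bromo-1,3-difluorobenzene | Fc1cc(OCc2ccccc2)cc(F)c1Br | intermediate
10 | 1,5-bis(benzyloxy)-2-bromo-3-fluorobenzene | Fc1cc(OCc2ccccc2)cc(OCc2ccccc2)c1Br | intermediate
11 | [2,4-bis(benzyloxy)-6-fluorophenyl]lithium (not isolated) | [Li]c1c(F)cc(OCc2ccccc2)cc1OCc1ccccc1 | intermediate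
12 | (2S,3R)-1-[2,4-bis(benzyloxy)-6-fluorophenyl]-2-(benzyloxy)-3-hydroxy-3-[3,4,5-tris(benzyloxy)phenyl]propan-1-one | O[C@H](c1cc(OCc2ccccc2)c(OCc2ccccc2)c(OCc2ccccc2)c1)[C@H](OCc1ccccc1)C(=O)c1c(F)cc(OCc2ccccc2)cc1OCc1ccccc1 | intermediate
13 | (1R,2S,3R)-1-[2,4-bis(benzyloxy)-6-fluorophenyl]-2-(benzyloxy)-3-[3,4,5-tris(benzyloxy)phenyl]propane-1,3-diol | O[C@H](c1cc(OCc2ccccc2)c(OCc2ccccc2)c(OCc2ccccc2)c1)[C@H](OCc1ccccc1)[C@H](O)c1c(F)cc(OCc2ccccc2)cc1OCc1ccccc1 | intermediate
14 | potassium alkoxide of 13 at the C3 hydroxyl, the future O1 (not isolated) | [K+].[O-][C@H](c1cc(OCc2ccccc2)c(OCc2ccccc2)c(OCc2ccccc2)c1)[C@H](OCc1ccccc1)[C@H](O)c1c(F)cc(OCc2ccccc2)cc1OCc1ccccc1 | intermediate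
15 | (2R,3R,4R)-3,5,7-tris(benzyloxy)-2-[3,4,5-tris(benzyloxy)phenyl]chroman-4-ol (all-cis) | O[C@H]1[C@@H](OCc2ccccc2)[C@@H](c2cc(OCc3ccccc3)c(OCc3ccccc3)c(OCc3ccccc3)c2)Oc2cc(OCc3ccccc3)cc(OCc3ccccc3)c12 | intermediate
16 | (2R,3R,4R)-3,5,7-tris(benzyloxy)-8-bromo-2-[3,4,5-tris(benzyloxy)phenyl]chroman-4-ol | O[C@H]1[C@@H](OCc2ccccc2)[C@@H](c2cc(OCc3ccccc3)c(OCc3ccccc3)c(OCc3ccccc3)c2)Oc2c(Br)c(OCc3ccccc3)cc(OCc3ccccc3)c12 | intermediate
17 | (−)-epigallocatechin, (2R,3R) | O[C@@H]1Cc2c(O)cc(O)cc2O[C@@H]1c1cc(O)c(O)c(O)c1 | starting material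
18 | (2R,3R)-5,7-bis(benzyloxy)-2-[3,4,5-tris(benzyloxy)phenyl]chroman-3-ol | O[C@@H]1Cc2c(OCc3ccccc3)cc(OCc3ccccc3)cc2O[C@@H]1c1cc(OCc2ccccc2)c(OCc2ccccc2)c(OCc2ccccc2)c1 | intermediate
19 | 3,4,5-tris(benzyloxy)benzoic acid | O=C(O)c1cc(OCc2ccccc2)c(OCc2ccccc2)c(OCc2ccccc2)c1 | starting material
20 | (2R,3R)-5,7-bis(benzyloxy)-2-[3,4,5-tris(benzyloxy)phenyl]chroman-3-yl 3,4,5-tris(benzyloxy)benzoate | O=C(O[C@@H]1Cc2c(OCc3ccccc3)cc(OCc3ccccc3)cc2O[C@@H]1c1cc(OCc2ccccc2)c(OCc2ccccc2)c(OCc2ccccc2)c1)c1cc(OCc2ccccc2)c(OCc2ccccc2)c(OCc2ccccc2)c1 | intermediate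
21 | (2R,3R)-5,7-bis(benzyloxy)-8-bromo-2-[3,4,5-tris(benzyloxy)phenyl]chroman-3-yl 3,4,5-tris(benzyloxy)benzoate | O=C(O[C@@H]1Cc2c(OCc3ccccc3)cc(OCc3ccccc3)c(Br)c2O[C@@H]1c1cc(OCc2ccccc2)c(OCc2ccccc2)c(OCc2ccccc2)c1)c1cc(OCc2ccccc2)c(OCc2ccccc2)c(OCc2ccccc2)c1 | intermediate
22 | (2R,3R)-3,5,7-tris(benzyloxy)-8-bromo-2-[3,4,5-tris(benzyloxy)phenyl]chroman-4-ylium cation (not isolated) | [CH+]1[C@@H](OCc2ccccc2)[C@@H](c2cc(OCc3ccccc3)c(OCc3ccccc3)c(OCc3ccccc3)c2)Oc2c(Br)c(OCc3ccccc3)cc(OCc3ccccc3)c12 | intermediate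
23 | protected dimer: tetradeca-O-benzyl-8,8-dibromo derivative of 24, upper C4 bonded to lower C6 and trans to the C3 benzyloxy group | O=C(O[C@@H]1Cc2c(c(Br)c(OCc3ccccc3)c([C@H]3c4c(OCc5ccccc5)cc(OCc5ccccc5)c(Br)c4O[C@H](c4cc(OCc5ccccc5)c(OCc5ccccc5)c(OCc5ccccc5)c4)[C@@H]3OCc3ccccc3)c2OCc2ccccc2)O[C@@H]1c1cc(OCc2ccccc2)c(OCc2ccccc2)c(OCc2ccccc2)c1)c1cc(OCc2ccccc2)c(OCc2ccccc2)c(OCc2ccccc2)c1 | intermediate
24 | epigallocatechin-(4β→6)-epigallocatechin 3-O-gallate, upper unit (2R,3R,4S), lower unit (2R,3R) | O=C(O[C@@H]1Cc2c(cc(O)c([C@H]3c4c(O)cc(O)cc4O[C@H](c4cc(O)c(O)c(O)c4)[C@@H]3O)c2O)O[C@@H]1c1cc(O)c(O)c(O)c1)c1cc(O)c(O)c(O)c1 | target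

**Count and risks**

Total step count: 14. Longest linear sequence: 9 steps (steps 1, 2, 3, 6, 7, 8, 9, 13, 14).

Steps most likely to fail:

Step 13. What may go wrong is self-condensation of the electrophile through its own free C6, together with slow attack by the hindered C6 of 21, so that oligomers form. The fallback sets out from 15. Both free ring A positions are brominated (NBS, 2.1 equiv, CH2Cl2, −78 → −20 °C) to the 6,8-dibromo flavan-4-ol F1, which can no longer act as a nucleophile. Coupling of F1 with 21 (1.2 equiv) under BF3·OEt2 catalysis gives the tribrominated protected dimer F2. Hydrogenolysis of F2 as in step 14 (Et3N 3.3 equiv) comes back to the route at 24.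

Step 8. What may go wrong is slow substitution at the C–F carbon, which carries no activating group, so that the alkoxide decomposes on prolonged heating. The fallback sets out from ketone 12 and closes the same O1–C8a bond while the ortho carbonyl group activates the fluoride (K2CO3, DMF, 0 °C → rt, short contact so that C3 does not epimerise), giving the 2,3-cis flavan-4-one F3. Reduction with NaBH4 (THF/MeOH, −40 °C), hydride entering anti to the axial C3 benzyloxy group, should give the all-cis carbinol and comes back to the route at 15.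

Step 6. What may go wrong is loss of lithium fluoride from the ortho-fluoro aryllithium (aryne formation) and retro-aldol cleavage of the lithium β-alkoxide before the addition is complete. The fallback sets out from imide 6. The auxiliary is exchanged for a thioester (LiSEt, THF, 0 °C) to give the S-ethyl thioester F4. Bromide 10 is turned into the thermally robust arylzinc chloride F5 (iPrMgCl·LiCl, THF, 0 °C; then ZnCl2). Fukuyama coupling of F4 with F5 (PdCl2(PPh3)2, THF/toluene, rt) comes back to the route at 12.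

**Further compounds**

F1 | step 13 | (2R,3R,4R)-3,5,7-tris(benzyloxy)-6,8-dibromo-2-[3,4,5-tris(benzyloxy)phenyl]chroman-4-ol | O[C@H]1[C@@H](OCc2ccccc2)[C@@H](c2cc(OCc3ccccc3)c(OCc3ccccc3)c(OCc3ccccc3)c2)Oc2c(Br)c(OCc3ccccc3)c(Br)c(OCc3ccccc3)c12
F2 | step 13 | protected dimer as 23 with bromine at C6 and C8 of the upper unit and at C8 of the lower unit | O=C(O[C@@H]1Cc2c(c(Br)c(OCc3ccccc3)c([C@H]3c4c(OCc5ccccc5)c(Br)c(OCc5ccccc5)c(Br)c4O[C@H](c4cc(OCc5ccccc5)c(OCc5ccccc5)c(OCc5ccccc5)c4)[C@@H]3OCc3ccccc3)c2OCc2ccccc2)O[C@@H]1c1cc(OCc2ccccc2)c(OCc2ccccc2)c(OCc2ccccc2)c1)c1cc(OCc2ccccc2)c(OCc2ccccc2)c(OCc2ccccc2)c1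
F3 | step 8 | (2R,3S)-3,5,7-tris(benzyloxy)-2-[3,4,5-tris(benzyloxy)phenyl]chroman-4-one (2,3-cis) | O=C1[C@@H](OCc2ccccc2)[C@@H](c2cc(OCc3ccccc3)c(OCc3ccccc3)c(OCc3ccccc3)c2)Oc2cc(OCc3ccccc3)cc(OCc3ccccc3)c12
F4 | step 6 | S-ethyl (2S,3R)-2-(benzyloxy)-3-hydroxy-3-[3,4,5-tris(benzyloxy)phenyl]propanethioate | O[C@H](c1cc(OCc2ccccc2)c(OCc2ccccc2)c(OCc2ccccc2)c1)[C@H](OCc1ccccc1)C(=O)SCC
F5 | step 6 | [2,4-bis(benzyloxy)-6-fluorophenyl]zinc chloride | Cl[Zn]c1c(F)cc(OCc2ccccc2)cc1OCc1ccccc1
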